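The numbers in the tables are simulated from invented constants, noise included.

Take the green run and hold its last reading against the gas. In the green run, c(target) reached 123 mM by 120 s, more than the 32 mM of gas a saturated solution holds. Yet each target should take up one gas.

- green: electrophile 0.67 M; free base 3 equiv; gas 32 mM (held); run made earlier
- flask: electrophile 1.0 M; free base 3.00 equiv; gas 32 mM (held); time 2.5 min

- green (time / s: target / %, electrophile / %): 10.0: 1.4, 98.9; 30.0: 4.4, 94.5; 60.0: 8.6, 92.2; 80.0: 12.5, 87.6; 120: 18.4, 82.3

(scatter of a reading: 1 percentage point)

- at the start none of the gas is in solution
- no earlier run changes the charge of free base; that part of a forecast is a guess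

- how much target there is at 2.5 min, in percent of the electrophile charged
- the change that raises the amount of target at 2.5 min, in percent of the electrophile charged most ("none" if none brings more than 2 percentage points) (east / north-west / south / none)
- amount of target at 2.5 min, in percent of the electrophile charged, after north-west

- east: doubling the amount of free base, all else as stated
- north-west: doubling the saturation concentration of gas, all else as stated
- south: doubling the transfer coefficient of the gas, all else as stated

I cleared this up by counting turnovers, that is, target made per saturated load of gas. The green run had 3.85 behind it, which counts gas ending in target, so the gas had refilled the solution at least that many times over. That gave 1.93 min⁻¹, the turnover rate, in the usual term a turnover frequency.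

The scatter hid whether this rate followed the electrophile. So I took two cases for the flask. At the same rate it would make 4.82 turnovers, or 15.4% target. With the rate scaled to the electrophile charge it would make 7.19, or 23.0% target. At equal turnovers, doubling the saturation concentration doubles the target, so I chose north-west.

The forecast gave 16%, chose north-west and put 31.5% after it, holding that “Doubling the saturation concentration doubles the driving force whatever the regime”. Its 16% lay inside my two cases, near the low end.

The flask gave 20.9%. North-west was the best change, gaining 17 percentage points and reaching 38.1%, which was 6.6 points above the forecast.

    gas ⇌ nucleophile, rate k1*(csat - [nucleophile]) (kL = 0.270 s⁻¹)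
    electrophile + nucleophile → acid set free + target (k = 0.0720 L mol⁻¹ s⁻¹)
    acid set free + free base ⇌ salt of the base (K = 5.20 L mol⁻¹, k = 0.0130 L mol⁻¹ s⁻¹)
    nucleophile + acid set free ⇌ protonated nucleophile, settled at all times (K = 1400 L mol⁻¹)

The flask made 6.52 turnovers at 2.61 min⁻¹, faster than the green run's 1.93 min⁻¹. The flask's target stood at 20.9% because the run was short: left ten times as long, the flask reached 95.0%, a gain of 74 points. The neighbour read at 10 min had 20.4 turnovers behind it, averaging 2.04 min⁻¹, and held 65.4% target.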